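The readings were computed with made-up constants; scatter was added.

The birch run lost Q faster in its first 5.00 min than in the next 5.00 min, by a factor 6.62 against 2.80, so we take Q to leave by the pair step to J beside the single step to Z.

common to all: Q 0.30 M

|  | remark | time |
|---|---|---|
| birch | the very flask that is asked about, followed so far |  |
| flask |  | 1.0 h |

birch run (percent of the Q charged)

| time / min | Z / % | D / % | Q / % |
|---|---|---|---|
| 2.50 | 19.3 | 0 | 31.0 |
| 3.00 | 20.8 | 0.1 | 26.1 |
| 5.00 | 26.5 | 0 | 15.1 |
| 6.00 | 26.6 | 0 | 12.3 |
| 10.0 | 28.1 | 1.0 | 5.4 |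
| 12.0 | 27.7 | 0.4 | 4.4 |
| 20.0 | 23.0 | 1.4 | 1.8 |

(each reading ± 0.5 percentage points)

* the best time, 1.0 h at the latest, for Z
* the amount of Z, in percent of the Q charged, at that time

- percentages count the Q that a species holds: one J counts as two
- what may be going on: Z -> X; X -> D; 2 Q -> J; X -> L; Q -> Z

How much of the charge reaches Z? With these two steps, the charged c_Q over the present c_Q, plus a constant, grows exponentially in time. The birch readings at 5.00 min and 10.0 min therefore put that constant at about 4.04. We call it the pull: the rate at which the pair step uses Q over the rate at which the single step uses it, at the charged c_Q. The same readings put the single step at about 0.150 min⁻¹. The selectivity to Z, ln(1 + pull)/pull, comes to 40.0% of the charge, and J takes the rest.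

How fast does Z leak away? From 12.0 min to 20.0 min we reckon that Q fed Z 2.3 percentage points, yet the Z readings fell, which gives a leak of about 0.0346 min⁻¹.

Z stops rising where the feed equals the leak. With Z near its reading of 28.1%, that means Q at 6.48%, which we reckon comes at 0.150 h.

The forecast gives 28% at 0.15 h, holding that “Most Q is therefore lost to J”.

The flask gives 28.2% at 0.155 h.

    Z → X (k = 5.58 × 10⁻⁴ s⁻¹)
    X → D (k = 0.00244 s⁻¹)
    2 Q → J (k = 0.0163 M⁻¹ s⁻¹)
    X → L (k = 0.0354 s⁻¹)
    Q → Z (k = 0.00250 s⁻¹)

J ends at 59.3% after 10.0 h, against the 60.0% reckoned. A neighbour flask charged with 1.2 M of Q, with the time and all else held, does not reach the forecast's peak. Its pull is 16.2 and its share to Z 17.6%, which leaves 82.4% for J and, scaling the peak by the share, 12.4% for Z. That flask holds 82.0% of J after 1.00 h, and its Z peaks at 13.0%.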